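The ten-membered ring is disconnected at C2–C3 (germacrane numbering) by an oxy-Cope retron. The E-C1=C10 olefin and the C4=C5 olefin hidden behind the epoxide stand in a 1,5-relationship across C2–C3, so the ring maps onto a six-membered ring C5–C10 that already bears the C6 oxygen and the C7 isopropyl group. In one operation the [3,3] shift of a potassium alkoxide forms C2–C3, cleaves C5–C10, expands six to ten, fixes both ring-E olefins and sets C3 through the chair; the C5 enolate is kept as its triflate. The precursor is a trans-1,2-dialkenylcyclohexanol: C5 carbinol with an E-configured C4=C3–OPMB arm, C10 methyl and vinyl, C6 OTBS, C7 isopropyl.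

Key step: step 10

Remarks made before the steps
- Numbering: germacrane numbering is used for every ring position (C1–C10; C10 and C4 carry the methyl groups, C7 the isopropyl group), also in the six-membered intermediates (ring C5–C10).
- Assumption on the chemistry: the (S,R,R) enantiomer of the binaphthyl bis(1-phenylethyl)phosphoramidite ligand is taken to deliver isopropyl to the face that gives the 3S ketone, as it does for simple dialkylzincs; if isopropyl behaved oppositely, the (R,S,S) ligand would be used.
- Structure check: the precursor 20 and the triflate 23 were traced through the chair transition state and agree with each other and with the target (3S,4R,5R,6S,7R). One point of nomenclature needs care: the C4=C5 bond of 22 and 23 is E in the ring sense (C3 trans to C6) but Z by the CIP rules, because the oxygen on C5 outranks C6.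
- Protecting groups: TBS on C6 and PMB on C3 are kept. TBS on the secondary C6 oxygen is not expected to move to the hindered tertiary C5 alkoxide or to the less basic enolate oxygen.

Step 1
Reactants: 1 cyclohex-2-en-1-one; 2 diisopropylzinc
Product: 4 (2R,3R)-2-bromo-3-isopropylcyclohexan-1-one (trans), via isopropylzinc enolate 3 (not isolated)
Conditions: Cu(OTf)2 (2 mol %), (S,R,R)-binaphthyl bis(1-phenylethyl)phosphoramidite (4 mol %), toluene, −30 °C; then NBS, THF, −78 °C
Reagents that add atoms: N-bromosuccinimide, O=C1CCC(=O)N1Br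
Why: Cu(OTf)2/phosphoramidite-catalysed asymmetric conjugate addition of the dialkylzinc sets C7 (3S in the ketone) under ligand control, and the regiodefined zinc enolate undergoes electrophilic α-bromination at C6 anti to the new isopropyl group, which should give the trans bromo ketone.

Step 2
Reactants: 4 (2R,3R)-2-bromo-3-isopropylcyclohexan-1-one
Product: 6 (2S,3R)-2-hydroxy-3-isopropylcyclohexan-1-one (cis), via formate ester 5 (not isolated)
Conditions: HCO2Cs, DMF, 0 °C to rt; then KHCO3 (cat.), MeOH, 0 °C
Reagents that add atoms: caesium formate, [Cs+].[O-]C=O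
Why: SN2 displacement on the carbonyl-activated secondary bromide by weakly basic formate inverts C6, which places oxygen cis to the C7 isopropyl group (6S), and the labile formate is cleaved by mild methanolysis that should not enolise the α-hydroxy ketone.

Step 3
Reactants: 6 (2S,3R)-2-hydroxy-3-isopropylcyclohexan-1-one
Product: 7 (2S,3R)-2-[(tert-butyldimethylsilyl)oxy]-3-isopropylcyclohexan-1-one
Conditions: TBSOTf, 2,6-lutidine, CH2Cl2, −78 °C
Reagents that add atoms: tert-butyldimethylsilyl triflate, CC(C)(C)[Si](C)(C)OS(=O)(=O)C(F)(F)F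
Why: Silyl triflate silylation of the hindered secondary alcohol at low temperature; the TBS ether tolerates the amide bases, the organolithium and the potassium alkoxide chemistry ahead and is later removed by fluoride without affecting the PMB ether.

Step 4
Reactants: 7 (2S,3R)-2-[(tert-butyldimethylsilyl)oxy]-3-isopropylcyclohexan-1-one
Product: 9 (2S,3R,6Z)-2-[(tert-butyldimethylsilyl)oxy]-6-(hydroxymethylidene)-3-isopropylcyclohexan-1-one, via lithium enolate 8 (not isolated)
Conditions: LiN(iPr)2, THF, −78 °C; then HCO2CH2CF3, −78 °C to 0 °C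
Reagents that add atoms: 2,2,2-trifluoroethyl formate, O=COCC(F)(F)F
Why: Kinetic deprotonation by the hindered amide base occurs at the C10 methylene and not at the branched, silyloxy-bearing C6–H, and the enolate is C-formylated by the activated formate (crossed Claisen condensation) to the chelated hydroxymethylene ketone.

Step 5
Reactants: 9 (2S,3R,6Z)-2-[(tert-butyldimethylsilyl)oxy]-6-(hydroxymethylidene)-3-isopropylcyclohexan-1-one
Product: 10 (1S,3S,4R)-3-[(tert-butyldimethylsilyl)oxy]-4-isopropyl-1-methyl-2-oxocyclohexane-1-carbaldehyde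
Conditions: MeI, K2CO3, acetone, rt
Reagents that add atoms: methyl iodide, CI
Why: C-alkylation of the β-keto aldehyde enolate builds the C10 quaternary centre; the C6 silyloxy group (pseudoaxial beside the enolate) and the cis C7 isopropyl group screen one face, so methyl should enter trans to both, the minor epimer and any O-methyl enol ether being removed by chromatography.

Step 6
Reactants: 10 (1S,3S,4R)-3-[(tert-butyldimethylsilyl)oxy]-4-isopropyl-1-methyl-2-oxocyclohexane-1-carbaldehyde
Product: 11 (2S,5R,6S)-6-[(tert-butyldimethylsilyl)oxy]-2-ethenyl-2-methyl-5-isopropylcyclohexan-1-one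
Conditions: Ph3PCH3Br, KN(SiMe3)2, THF, 0 °C; then 10, −78 °C to 0 °C
Reagents that add atoms: methyltriphenylphosphonium bromide, C[P+](c1ccccc1)(c1ccccc1)c1ccccc1.[Br-]
Why: Wittig methylenation is chemoselective for the aldehyde over the ketone flanked by a quaternary and a silyloxy-bearing carbon, and turns the non-enolisable formyl group into the C1=C2 vinyl group without touching C6 or C10.

Step 7
Reactants: 12 4-methoxybenzyl alcohol; 13 trichloroethylene
Product: 16 4-methoxybenzyl prop-1-yn-1-yl ether, via dichlorovinyl ether 14 (not isolated), via lithium alkynyl ether 15 (not isolated)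
Conditions: KH, THF, 0 °C; Cl2C=CHCl, rt; n-BuLi, −78 °C to −40 °C; MeI, DMPU, −78 °C to rt
Reagents that add atoms: methyl iodide, CI
Why: Alkoxide addition–elimination on trichloroethylene gives the 1,2-dichlorovinyl ether, dehydrochlorination and chlorine–lithium exchange with n-BuLi give the lithium alkoxyacetylide, and C-methylation delivers the ynol ether (established one-flask alkynyl ether synthesis); the product is kept at or below room temperature because benzyl alkynyl ethers rearrange on heating.

Step 8
Reactants: 16 4-methoxybenzyl prop-1-yn-1-yl ether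
Product: 18 (E)-2-iodoprop-1-en-1-yl 4-methoxybenzyl ether, via alkenylzirconocene chloride 17 (not isolated)
Conditions: Cp2Zr(H)Cl, THF, rt; then I2 (1 equiv), −78 °C to 0 °C
Reagents that add atoms: iodine, II
Why: syn-Hydrozirconation of the polarised ynol ether delivers hydride to the oxygen-bearing carbon and zirconium to the methyl-bearing carbon (as with ethoxyacetylene), and iodinolysis of the C–Zr bond with retention should give the E iodide in which iodine is trans to oxygen.

Step 9
Reactants: 18 (E)-2-iodoprop-1-en-1-yl 4-methoxybenzyl ether; 11 (2S,5R,6S)-6-[(tert-butyldimethylsilyl)oxy]-2-ethenyl-2-methyl-5-isopropylcyclohexan-1-one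
Product: 20 (1S,2S,5R,6S)-6-[(tert-butyldimethylsilyl)oxy]-2-ethenyl-1-{(1E)-1-[(4-methoxybenzyl)oxy]prop-1-en-2-yl}-2-methyl-5-isopropylcyclohexan-1-ol, via alkenyllithium 19 (not isolated)
Conditions: t-BuLi (2 equiv), Et2O, −100 °C to −78 °C; then 11, −78 °C; aq NH4Cl
Reagents that add atoms: none
Why: Iodine–lithium exchange with retention gives the alkenyllithium, used at once at low temperature because lithium is anti to the β-alkoxy group, and 1,2-addition to the ketone should occur on the face opposite the C10 vinyl and C6 silyloxy groups (Felkin–Anh and steric control, the C7 isopropyl blocking the other trajectory), setting C5 with the two alkenyl groups trans.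

Step 10
Reactants: 20 (1S,2S,5R,6S)-6-[(tert-butyldimethylsilyl)oxy]-2-ethenyl-1-{(1E)-1-[(4-methoxybenzyl)oxy]prop-1-en-2-yl}-2-methyl-5-isopropylcyclohexan-1-ol
Product: 23 (1(10)E,4Z,3S,6S,7R)-6-[(tert-butyldimethylsilyl)oxy]-3-[(4-methoxybenzyl)oxy]germacra-1(10),4-dien-5-yl trifluoromethanesulfonate, via potassium alkoxide 21 (not isolated), via potassium enolate 22 (not isolated)
Conditions: KN(SiMe3)2, 18-crown-6, THF, −78 °C to rt; then PhNTf2, −78 °C to 0 °C; aq NH4Cl
Reagents that add atoms: N-phenylbis(trifluoromethanesulfonimide), O=S(=O)(N(c1ccccc1)S(=O)(=O)C(F)(F)F)C(F)(F)F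
Why: KN(SiMe3)2 with 18-crown-6 turns 20 into the loosely paired potassium alkoxide 21, whose charge weakens the C5–C10 bond so that a concerted [3,3] sigmatropic shift (anionic oxy-Cope rearrangement) forms C2–C3 as C5–C10 breaks and gives enolate 22, which PhNTf2 sulfonylates on oxygen. The closest known reaction type is the anionic oxy-Cope ring expansion of trans-1,2-divinylcyclohexanols to E-cyclodec-5-enones with electrophilic capture of the regiodefined enolate; an alkoxy group on a vinyl terminus and triflimide capture are ordinary variations of it. No ring is formed by end-to-end cyclisation, so no exo or endo mode applies: the six-membered ring C5–C10 opens into the ten-membered ring by a four-atom ring expansion within a six-centre chair array. The one new stereocentre, C3 (S), is controlled by that chair: the E enol ether places OPMB equatorial and the sense of the chair is fixed by the C5 and C10 configurations, while the equatorial C6 and C9 ring bonds become the trans ring bonds of the new C4=C5 and C1=C10 olefins. The step needs chair over boat and O-capture before the β-alkoxy enolate can expel the C3 alkoxide; the trans alkenyl groups, both equatorial, can only overlap in a chair, the C3–O bond lies close to the enolate plane because the ring holds C2–C3 perpendicular to it, and triflation follows at −78 °C as soon as the shift is complete. The reactive chair has the C7 isopropyl group axial and 1,3 to the alkoxide oxygen, a cost offset by the fact that the other chair has both alkenyl groups axial with a C6-silyloxy/C10-vinyl diaxial contact and cannot rearrange.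

Step 11
Reactants: 23 (1(10)E,4Z,3S,6S,7R)-6-[(tert-butyldimethylsilyl)oxy]-3-[(4-methoxybenzyl)oxy]germacra-1(10),4-dien-5-yl trifluoromethanesulfonate
Product: 24 (1(10)E,4E,3S,6S,7R)-6-[(tert-butyldimethylsilyl)oxy]-3-[(4-methoxybenzyl)oxy]germacra-1(10),4-diene
Conditions: Pd(OAc)2 (10 mol %), PPh3 (20 mol %), HCO2H, n-Bu3N, DMF, 50 °C
Reagents that add atoms: none
Why: Pd-catalysed formate reduction of the enol triflate (oxidative addition, decarboxylation of the formate ligand, C–H reductive elimination) replaces OTf by H with retention of olefin geometry, giving the E-C4=C5 olefin; the temperature is kept below that at which cyclodeca-1,5-dienes undergo Cope rearrangement.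

Step 12
Reactants: 24 (1(10)E,4E,3S,6S,7R)-6-[(tert-butyldimethylsilyl)oxy]-3-[(4-methoxybenzyl)oxy]germacra-1(10),4-diene
Product: 25 (1(10)E,4E,3S,6S,7R)-3-[(4-methoxybenzyl)oxy]germacra-1(10),4-dien-6-ol
Conditions: Bu4NF, THF, 0 °C to rt; aq NH4Cl
Reagents that add atoms: none
Why: Fluoride cleaves the Si–O bond selectively, leaves the PMB ether, and frees the C6 allylic alcohol needed to direct the epoxidation.

Step 13
Reactants: 25 (1(10)E,4E,3S,6S,7R)-3-[(4-methoxybenzyl)oxy]germacra-1(10),4-dien-6-ol
Product: 26 (1(10)E,3S,4R,5R,6S,7R)-4,5-epoxy-3-[(4-methoxybenzyl)oxy]germacr-1(10)-en-6-ol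
Conditions: VO(acac)2 (5 mol %), t-BuOOH, CH2Cl2, 0 °C
Reagents that add atoms: tert-butyl hydroperoxide, CC(C)(C)OO
Why: Hydroxyl-directed epoxidation by the vanadium alkyl peroxide bound to the C6 alkoxide is selective for the allylic C4=C5 bond over C1=C10 and should deliver oxygen to the outer face of the olefin, the face that carries the C6 oxygen when C6–H eclipses the double bond to avoid A(1,3) strain with the C4 methyl group (threo mode), setting 4R and 5R.

Step 14
Reactants: 26 (1(10)E,3S,4R,5R,6S,7R)-4,5-epoxy-3-[(4-methoxybenzyl)oxy]germacr-1(10)-en-6-ol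
Product: 27 (1(10)E,3S,4R,5R,6S,7R)-4,5-epoxy-3-[(4-methoxybenzyl)oxy]germacr-1(10)-en-6-yl acetate
Conditions: Ac2O, Et3N, DMAP (cat.), CH2Cl2, rt
Reagents that add atoms: acetic anhydride, CC(=O)OC(C)=O
Why: DMAP-catalysed acylation of the only free hydroxyl group installs the C6 acetate; the epoxide and the PMB ether are inert.

Step 15
Reactants: 27 (1(10)E,3S,4R,5R,6S,7R)-4,5-epoxy-3-[(4-methoxybenzyl)oxy]germacr-1(10)-en-6-yl acetate
Product: 28 (1(10)E,3S,4R,5R,6S,7R)-4,5-epoxy-3-hydroxygermacr-1(10)-en-6-yl acetate
Conditions: DDQ, CH2Cl2/pH 7 phosphate buffer, 0 °C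
Reagents that add atoms: none
Why: Oxidative PMB cleavage (hydride abstraction by DDQ, hydrolysis of the oxocarbenium ion) under buffered conditions frees the C3 hydroxyl group; it is placed after the epoxidation because C3 is then no longer allylic and cannot be over-oxidised, and the buffer protects the epoxide from acid-induced transannular attack by C1=C10.

Step 16
Reactants: 28 (1(10)E,3S,4R,5R,6S,7R)-4,5-epoxy-3-hydroxygermacr-1(10)-en-6-yl acetate; 29 angelic acid [(2Z)-2-methylbut-2-enoic acid]
Product: 31 (1(10)E,3S,4R,5R,6S,7R)-6-acetoxy-4,5-epoxygermacr-1(10)-en-3-yl (2Z)-2-methylbut-2-enoate (target), via mixed anhydride 30 (not isolated)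
Conditions: 29, 2,4,6-Cl3C6H2COCl, Et3N, toluene, rt; then 28, 75 °C
Reagents that add atoms: none
Why: Yamaguchi esterification, in which the trichlorobenzoyl mixed anhydride acylates the hindered C3 alcohol at the less hindered angeloyl carbonyl under conditions that preserve the Z geometry of angelates.

Compound list
1 | cyclohex-2-en-1-one | O=C1C=CCCC1 | starting material
2 | diisopropylzinc | CC(C)[Zn]C(C)C | starting material
3 | isopropylzinc enolate of (S)-3-isopropylcyclohexanone (C5=C6 enolate, formed in the flask) | CC(C)[Zn]OC1=C[C@@H](C(C)C)CCC1 | intermediate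
4 | (2R,3R)-2-bromo-3-isopropylcyclohexan-1-one (Br trans to isopropyl) | O=C1[C@H](Br)[C@@H](C(C)C)CCC1 | intermediate
5 | (2S,3R)-2-(formyloxy)-3-isopropylcyclohexan-1-one (cis, formed in the flask) | O=C1[C@@H](OC=O)[C@@H](C(C)C)CCC1 | intermediate
6 | (2S,3R)-2-hydroxy-3-isopropylcyclohexan-1-one (OH cis to isopropyl) | O=C1[C@@H](O)[C@@H](C(C)C)CCC1 | intermediate
7 | (2S,3R)-2-[(tert-butyldimethylsilyl)oxy]-3-isopropylcyclohexan-1-one | O=C1[C@@H](O[Si](C)(C)C(C)(C)C)[C@@H](C(C)C)CCC1 | intermediate
8 | lithium (5R,6S)-6-[(tert-butyldimethylsilyl)oxy]-5-isopropylcyclohex-1-en-1-olate (C5=C10 enolate, formed in the flask) | [Li]OC1=CCC[C@H](C(C)C)[C@@H]1O[Si](C)(C)C(C)(C)C | intermediate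
9 | (2S,3R,6Z)-2-[(tert-butyldimethylsilyl)oxy]-6-(hydroxymethylidene)-3-isopropylcyclohexan-1-one | O=C1[C@@H](O[Si](C)(C)C(C)(C)C)[C@@H](C(C)C)CC/C1=C/O | intermediate
10 | (1S,3S,4R)-3-[(tert-butyldimethylsilyl)oxy]-4-isopropyl-1-methyl-2-oxocyclohexane-1-carbaldehyde (methyl trans to OTBS and isopropyl) | O=C1[C@@H](O[Si](C)(C)C(C)(C)C)[C@@H](C(C)C)CC[C@@]1(C)C=O | intermediate
11 | (2S,5R,6S)-6-[(tert-butyldimethylsilyl)oxy]-2-ethenyl-2-methyl-5-isopropylcyclohexan-1-one (vinyl, OTBS and isopropyl all cis) | O=C1[C@@H](O[Si](C)(C)C(C)(C)C)[C@@H](C(C)C)CC[C@@]1(C)C=C | intermediate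
12 | 4-methoxybenzyl alcohol | COc1ccc(CO)cc1 | starting material
13 | trichloroethylene | ClC=C(Cl)Cl | starting material
14 | (E)-1,2-dichlorovinyl 4-methoxybenzyl ether (formed in the flask) | COc1ccc(CO/C(Cl)=C\Cl)cc1 | intermediate
15 | lithium [(4-methoxybenzyl)oxy]acetylide (formed in the flask) | COc1ccc(COC#C[Li])cc1 | intermediate
16 | 4-methoxybenzyl prop-1-yn-1-yl ether | COc1ccc(COC#CC)cc1 | intermediate
17 | chlorobis(cyclopentadienyl){(E)-1-[(4-methoxybenzyl)oxy]prop-1-en-2-yl}zirconium (Zr trans to O, formed in the flask) | COc1ccc(CO/C=C(\C)[Zr](Cl)(C2C=CC=C2)C2C=CC=C2)cc1 | intermediate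
18 | (E)-2-iodoprop-1-en-1-yl 4-methoxybenzyl ether (I trans to O) | COc1ccc(CO/C=C(\C)I)cc1 | intermediate
19 | (Z)-1-[(4-methoxybenzyl)oxy]prop-1-en-2-yllithium (Li trans to O, formed in the flask) | COc1ccc(CO/C=C(\C)[Li])cc1 | intermediate
20 | (1S,2S,5R,6S)-6-[(tert-butyldimethylsilyl)oxy]-2-ethenyl-1-{(1E)-1-[(4-methoxybenzyl)oxy]prop-1-en-2-yl}-2-methyl-5-isopropylcyclohexan-1-ol (alkenyl groups trans) | O[C@@]1(/C(C)=C/OCc2ccc(OC)cc2)[C@@H](O[Si](C)(C)C(C)(C)C)[C@@H](C(C)C)CC[C@@]1(C)C=C | intermediate
21 | potassium alkoxide of 20 (formed in the flask) | [K+].[O-][C@@]1(/C(C)=C/OCc2ccc(OC)cc2)[C@@H](O[Si](C)(C)C(C)(C)C)[C@@H](C(C)C)CC[C@@]1(C)C=C | intermediate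
22 | potassium (1(10)E,4Z,3S,6S,7R)-6-[(tert-butyldimethylsilyl)oxy]-3-[(4-methoxybenzyl)oxy]germacra-1(10),4-dien-5-olate (formed in the flask) | [K+].COc1ccc(CO[C@H]2C/C=C(\C)CC[C@H](C(C)C)[C@H](O[Si](C)(C)C(C)(C)C)/C([O-])=C2\C)cc1 | intermediate
23 | (1(10)E,4Z,3S,6S,7R)-6-[(tert-butyldimethylsilyl)oxy]-3-[(4-methoxybenzyl)oxy]germacra-1(10),4-dien-5-yl trifluoromethanesulfonate (C3 trans to C6 across C4=C5) | COc1ccc(CO[C@H]2C/C=C(\C)CC[C@H](C(C)C)[C@H](O[Si](C)(C)C(C)(C)C)/C(OS(=O)(=O)C(F)(F)F)=C2\C)cc1 | intermediate
24 | (1(10)E,4E,3S,6S,7R)-6-[(tert-butyldimethylsilyl)oxy]-3-[(4-methoxybenzyl)oxy]germacra-1(10),4-diene | COc1ccc(CO[C@H]2C/C=C(\C)CC[C@H](C(C)C)[C@H](O[Si](C)(C)C(C)(C)C)/C=C2\C)cc1 | intermediate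
25 | (1(10)E,4E,3S,6S,7R)-3-[(4-methoxybenzyl)oxy]germacra-1(10),4-dien-6-ol | COc1ccc(CO[C@H]2C/C=C(\C)CC[C@H](C(C)C)[C@H](O)/C=C2\C)cc1 | intermediate
26 | (1(10)E,3S,4R,5R,6S,7R)-4,5-epoxy-3-[(4-methoxybenzyl)oxy]germacr-1(10)-en-6-ol | COc1ccc(CO[C@H]2C/C=C(\C)CC[C@H](C(C)C)[C@H](O)[C@H]3O[C@]23C)cc1 | intermediate
27 | (1(10)E,3S,4R,5R,6S,7R)-4,5-epoxy-3-[(4-methoxybenzyl)oxy]germacr-1(10)-en-6-yl acetate | COc1ccc(CO[C@H]2C/C=C(\C)CC[C@H](C(C)C)[C@H](OC(C)=O)[C@H]3O[C@]23C)cc1 | intermediate
28 | (1(10)E,3S,4R,5R,6S,7R)-4,5-epoxy-3-hydroxygermacr-1(10)-en-6-yl acetate | O[C@H]1C/C=C(\C)CC[C@H](C(C)C)[C@H](OC(C)=O)[C@H]2O[C@]12C | intermediate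
29 | angelic acid, (2Z)-2-methylbut-2-enoic acid | C/C=C(/C)C(=O)O | starting material
30 | angelic 2,4,6-trichlorobenzoic mixed anhydride (formed in the flask) | C/C=C(/C)C(=O)OC(=O)c1c(Cl)cc(Cl)cc1Cl | intermediate
31 | (1(10)E,3S,4R,5R,6S,7R)-6-acetoxy-4,5-epoxygermacr-1(10)-en-3-yl (2Z)-2-methylbut-2-enoate | C/C=C(/C)C(=O)O[C@H]1C/C=C(\C)CC[C@H](C(C)C)[C@H](OC(C)=O)[C@H]2O[C@]12C | target

Total step count: 16.
Longest linear sequence: 14 steps (steps 1–6, then 9–16); the alkenyl iodide arm takes 2 steps (7 and 8).

The three steps most likely to fail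

Step 10 (key step). The rearrangement has to pass through the less populated chair with the C7 isopropyl group axial, so it may be slow. While it proceeds, the free potassium enolate may expel the C3 alkoxide or be sulfonylated incompletely at its hindered oxygen. The fallback separates rearrangement from triflation. Setting out from 20, the same alkoxide rearrangement is quenched at −78 °C with Me3SiCl in place of the triflimide to give the trimethylsilyl enol ether F1, which is isolated. MeLi in THF at 0 °C then releases the regiodefined lithium enolate F2, and N-(5-chloropyridin-2-yl)bis(trifluoromethanesulfonimide) at −78 °C converts it into the triflate. The route is rejoined at 23.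

Step 9. The alkenyllithium carries lithium anti to a β-alkoxy group and may fragment to propyne and lithium 4-methoxybenzyl oxide before it adds, and the hindered ketone may be enolised at C6 instead of attacked. A wrong regiochemistry in the hydrozirconation of step 8 would also surface here. The fallback builds the enol ether by olefination and needs neither 16 nor 18. Setting out from 11, 1-ethoxyvinyllithium (from ethyl vinyl ether and t-BuLi) adds to the ketone with the same facial preference to give the ethoxyvinyl carbinol F3. Dilute aqueous oxalic acid hydrolyses the enol ether to the α-hydroxy methyl ketone F4. Horner–Wittig addition of an excess of lithiated [(4-methoxybenzyloxy)methyl]diphenylphosphine oxide gives the β-hydroxy phosphine oxide F5; the diastereomer disposed for syn-elimination to the E enol ether is separated. KH with 18-crown-6 in THF then expels potassium diphenylphosphinate stereospecifically and leaves the potassium alkoxide in the flask. The route is rejoined at 21, from which step 10 continues.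

Step 2. The α-bromo ketone and the α-acyloxy ketone can both enolise under the carboxylate, which would erode the configuration at C6; elimination to the enone and acyloin transposition during methanolysis are further drains. The fallback inverts a configurationally stable alcohol instead of a labile bromide. Setting out from 1 and 2, the conjugate addition of step 1 is quenched with Me3SiOTf to give the silyl enol ether F6. Rubottom oxidation (mCPBA, then dilute aqueous HF) should place oxygen anti to the isopropyl group and give the trans hydroxy ketone F7. Mitsunobu reaction with 4-nitrobenzoic acid (PPh3, diisopropyl azodicarboxylate) inverts C6 to the cis 4-nitrobenzoate F8, and K2CO3 in MeOH at 0 °C removes the ester. The route is rejoined at 6.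

Further compounds
F1 | step 10 | (1(10)E,4Z,3S,6S,7R)-6-[(tert-butyldimethylsilyl)oxy]-3-[(4-methoxybenzyl)oxy]-5-[(trimethylsilyl)oxy]germacra-1(10),4-diene | COc1ccc(CO[C@H]2C/C=C(\C)CC[C@H](C(C)C)[C@H](O[Si](C)(C)C(C)(C)C)/C(O[Si](C)(C)C)=C2\C)cc1
F2 | step 10 | lithium (1(10)E,4Z,3S,6S,7R)-6-[(tert-butyldimethylsilyl)oxy]-3-[(4-methoxybenzyl)oxy]germacra-1(10),4-dien-5-olate | COc1ccc(CO[C@H]2C/C=C(\C)CC[C@H](C(C)C)[C@H](O[Si](C)(C)C(C)(C)C)/C(O[Li])=C2\C)cc1
F3 | step 9 | (1R,2S,5R,6S)-6-[(tert-butyldimethylsilyl)oxy]-2-ethenyl-1-(1-ethoxyethenyl)-2-methyl-5-isopropylcyclohexan-1-ol | O[C@@]1(C(=C)OCC)[C@@H](O[Si](C)(C)C(C)(C)C)[C@@H](C(C)C)CC[C@@]1(C)C=C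
F4 | step 9 | 1-{(1R,2S,5R,6S)-6-[(tert-butyldimethylsilyl)oxy]-2-ethenyl-1-hydroxy-2-methyl-5-isopropylcyclohexyl}ethan-1-one | O[C@@]1(C(C)=O)[C@@H](O[Si](C)(C)C(C)(C)C)[C@@H](C(C)C)CC[C@@]1(C)C=C
F5 | step 9 | β-hydroxy phosphine oxide from F4: C4 carbinol (methyl, hydroxyl) joined to C3 bearing OPMB and diphenylphosphinoyl, diastereomer that gives the E enol ether on syn-elimination | O[C@@]1([C@@](C)(O)[C@@H](OCc2ccc(OC)cc2)P(=O)(c2ccccc2)c2ccccc2)[C@@H](O[Si](C)(C)C(C)(C)C)[C@@H](C(C)C)CC[C@@]1(C)C=C
F6 | step 2 | {[(3R)-3-isopropylcyclohex-1-en-1-yl]oxy}trimethylsilane | C[Si](C)(C)OC1=C[C@@H](C(C)C)CCC1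
F7 | step 2 | (2R,3R)-2-hydroxy-3-isopropylcyclohexan-1-one (OH trans to isopropyl) | O=C1[C@H](O)[C@@H](C(C)C)CCC1
F8 | step 2 | (1S,2R)-2-isopropyl-6-oxocyclohexyl 4-nitrobenzoate (cis) | O=C1[C@@H](OC(=O)c2ccc(cc2)[N+](=O)[O-])[C@@H](C(C)C)CCC1
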